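The easy step was to treat each run's first reading as a steady rate and see how far that overshoots its last reading.

| flask | substrate | partner | free catalyst | time |
|---|---|---|---|---|
| eta | 0.0800 M | 0.160 M | 4.00 × 10⁻⁴ M |  |
| beta | 0.0320 M | 0.112 M | 4.00 × 10⁻⁴ M |  |
| theta | 0.120 M | 0.160 M | 4.00 × 10⁻⁴ M |  |
| epsilon | 0.170 M | 0.160 M | 4.00 × 10⁻⁴ M | 27 h |

| run | time / h | [target] / M |
|---|---|---|
| eta run | 3.9 | 0.01413 |
| eta run | 7.7 | 0.02465 |
| eta run | 12 | 0.03222 |
| eta run | 15 | 0.03640 |
| eta run | 19 | 0.03998 |
| eta run | 23 | 0.04260 |
| eta run | 27 | 0.04358 |
| beta run | 3.9 | 0.00732 |
| beta run | 7.7 | 0.01261 |
| beta run | 12 | 0.01614 |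
| beta run | 15 | 0.01820 |
| beta run | 19 | 0.01965 |
| beta run | 23 | 0.01981 |
| beta run | 27 | 0.02016 |
| theta run | 3.9 | 0.01655 |
| theta run | 7.7 | 0.02905 |
| theta run | 12 | 0.03892 |
| theta run | 15 | 0.04445 |
| theta run | 19 | 0.05046 |
| theta run | 23 | 0.05468 |
| theta run | 27 | 0.05773 |

(standard deviation of a reading: 2 × 10⁻⁴ M)

1. how the opening rate goes with [substrate] round the charge of the eta run: the exponent of the rate at two percent of substrate gone to target (one fixed amount of target, the same in the runs compared)
2. how the opening rate goes with [partner] round the charge of the eta run: the exponent of the rate at two percent of substrate gone to target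
3. target in the epsilon run at 27 h, as a share of the substrate charged

- Overall: substrate + partner -> target, with free catalyst as catalyst.
- Constant volume, constant temperature.
- "The second partner" is partner.
- An order is taken over about fifteen percent of the charge, up and down.

I built the epsilon run up in stages, taking the theta run as the large term because it has the same partner and free catalyst charges and the nearest substrate charge. First came the main step alone: the mean rate up to theta's first reading, held to 27 h, gives 0.115 M, or 67.4% of the epsilon charge.

Then I added the extra substrate as a correction. The first readings of eta and theta, which share a partner charge, give an exponent of 0.390, read at a fixed time. The rate therefore rises by a factor of 1.15, and the held target becomes 0.131 M. That is still below the partner charge of 0.160 M, so partner, the limiting reagent in epsilon, caps nothing at this stage.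

The rest went into one number, the keep factor: the target at the last reading divided by the held target. It reads 0.398 in beta, 0.445 in eta and 0.504 in theta. It climbs across these runs, but epsilon is charged with more substrate than partner, unlike those three, so I did not extend the climb and kept theta's value. That gave 0.0661 M, or 38.9% of the substrate charged.

The forecast, holding that “Rates die faster than the remaining reagents explain”, gave 0.42 for substrate, 0.45 for partner and 40% for epsilon, a little above my figure.

The simulation gave 0.45, 0.57 and 39.2%.

    free catalyst + substrate → loaded catalyst + by-product (316.1 /M/h)
    loaded catalyst + partner → target + free catalyst (117.0 /M/h)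
    free catalyst → spent catalyst (0.01991 /h)
    target + partner → side product (0.2268 /M/h)

The keep factor of the epsilon run came to 0.508. Taking away the reaction of target with partner to side product raised the epsilon target from 39.2% to 55.2%, so that reaction cost 16 percentage points.

(The runs stem from a simulated flask with constants of no real substance, noise included.)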